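## Retrosynthetic overview

1. Target ⇐ one fluoride deprotection of its tris(triethylsilyl) ether / 2-(trimethylsilyl)ethyl ester.
2. That compound ⇐ C12–C13 bond by a new nickel-catalysed reductive coupling of a C13 aldehyde (C13–C23 polyol–triene–oxazole) with a C1–C12 lactone enyne; this sets C13 and the E C11=C12 alkene.
3. Aldehyde ⇐ Evans syn aldol (C16, C17) on an oxazolyl trienal (Wittig, Horner–Wadsworth–Emmons), Claisen chain extension, Evans–Saksena anti reduction (C15).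
4. Enyne ⇐ cinchona desymmetrisation of 3-allylglutaric anhydride (C5), acrylate cross-metathesis, phosphoric-acid-catalysed (Z)-crotylboration (C7, C8), vinylboronate cross-metathesis, alkynyl Suzuki coupling.
5. Rings: the oxazole is bought; the δ-lactone is the only ring made (step 19, C7–OH onto the C5 acetate arm); no macrocycle is closed.

Assumption and numbering: locants run along the chain from the acid carbon C1 to C23 (the carbon bearing the oxazole); C5 carries the lactone acetate arm. The target is 5R,7R,8R,13R,15S,16S,17R with all six C=C bonds E. Compounds 1, 2, 4, 8, 15, 16, 18, 19, 27, 30 and 32 are taken as catalogue compounds. Transient anions, enolates and catalyst-bound species are not numbered.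

## Route

### Fragment A: C13–C23 aldehyde 14

Step 1
Reactants: 1 2-methyl-1,3-oxazole-4-carbaldehyde; 2 2-(triphenyl-λ5-phosphanylidene)propanal
Product: 3 (2E)-2-methyl-3-(2-methyl-1,3-oxazol-4-yl)prop-2-enal
Conditions: PhMe, 80 °C
Reagents that add atoms: none
Why: Wittig olefination with a stabilised ylide gives the E-trisubstituted C22=C23 enal and does not react further with the less electrophilic product.

Step 2
Reactants: 3 (2E)-2-methyl-3-(2-methyl-1,3-oxazol-4-yl)prop-2-enal; 4 ethyl (2E)-4-(diethoxyphosphoryl)-2-methylbut-2-enoate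
Product: 5 ethyl (2E,4E,6E)-2,6-dimethyl-7-(2-methyl-1,3-oxazol-4-yl)hepta-2,4,6-trienoate
Conditions: LiN(SiMe3)2, THF, −78 to 0 °C
Reagents that add atoms: none
Why: Vinylogous Horner–Wadsworth–Emmons olefination forms the C20=C21 bond E under thermodynamic control, while the E C18=C19 geometry is carried in by the phosphonate.

Step 3
Reactants: 5 ethyl (2E,4E,6E)-2,6-dimethyl-7-(2-methyl-1,3-oxazol-4-yl)hepta-2,4,6-trienoate
Product: 6 (2E,4E,6E)-2,6-dimethyl-7-(2-methyl-1,3-oxazol-4-yl)hepta-2,4,6-trien-1-ol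
Conditions: i-Bu2AlH (2.5 equiv), CH2Cl2, −78 °C; Rochelle salt
Reagents that add atoms: none
Why: 1,2-Reduction of a conjugated ester by i-Bu2AlH gives the allylic alcohol without touching the triene or the oxazole.

Step 4
Reactants: 6 (2E,4E,6E)-2,6-dimethyl-7-(2-methyl-1,3-oxazol-4-yl)hepta-2,4,6-trien-1-ol
Product: 7 (2E,4E,6E)-2,6-dimethyl-7-(2-methyl-1,3-oxazol-4-yl)hepta-2,4,6-trienal
Conditions: MnO2, CH2Cl2, rt, dark
Reagents that add atoms: none
Why: MnO2 oxidises allylic alcohols selectively and neutrally, so the sensitive trienal forms without isomerisation.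

Step 5
Reactants: 7 (2E,4E,6E)-2,6-dimethyl-7-(2-methyl-1,3-oxazol-4-yl)hepta-2,4,6-trienal; 8 (4R)-4-benzyl-3-propanoyl-1,3-oxazolidin-2-one
Product: 9 (4R)-4-benzyl-3-[(2R,3R,4E,6E,8E)-3-hydroxy-2,4,8-trimethyl-9-(2-methyl-1,3-oxazol-4-yl)nona-4,6,8-trienoyl]-1,3-oxazolidin-2-one
Conditions: n-Bu2BOTf, i-Pr2NEt, CH2Cl2, −78 to 0 °C; then 7, −78 to −10 °C; H2O2, pH 7 buffer, MeOH, 0 °C
Reagents that add atoms: none
Why: Evans syn aldol reaction; the Z boron enolate reacts through a Zimmerman–Traxler chair with the auxiliary dipole opposed, so the (R)-benzyl auxiliary delivers the 16,17-syn pair with C16 R and C17 R (target locants).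

Step 6
Reactants: 9 (4R)-4-benzyl-3-[(2R,3R,4E,6E,8E)-3-hydroxy-2,4,8-trimethyl-9-(2-methyl-1,3-oxazol-4-yl)nona-4,6,8-trienoyl]-1,3-oxazolidin-2-one
Product: 10 (2R,3R,4E,6E,8E)-3-hydroxy-N-methoxy-N,2,4,8-tetramethyl-9-(2-methyl-1,3-oxazol-4-yl)nona-4,6,8-trienamide
Conditions: MeONHMe·HCl, AlMe3, CH2Cl2/THF, −20 to 0 °C
Reagents that add atoms: N,O-dimethylhydroxylamine hydrochloride (CNOC.Cl)
Why: Aluminium-amide transamination of the imide, assisted by the free β-hydroxyl, cleaves the auxiliary at the exocyclic carbonyl without epimerising C16.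

Step 7
Reactants: 10 (2R,3R,4E,6E,8E)-3-hydroxy-N-methoxy-N,2,4,8-tetramethyl-9-(2-methyl-1,3-oxazol-4-yl)nona-4,6,8-trienamide
Product: 11 ethyl (4R,5R,6E,8E,10E)-5-hydroxy-4,6,10-trimethyl-11-(2-methyl-1,3-oxazol-4-yl)-3-oxoundeca-6,8,10-trienoate
Conditions: EtOAc, LiN(i-Pr)2 (4 equiv each), THF, −78 °C; aq NH4Cl
Reagents that add atoms: ethyl acetate (CCOC(C)=O)
Why: Crossed Claisen acylation of the pre-formed lithium ester enolate by the Weinreb amide stops at the ketone through the chelated tetrahedral intermediate, and the product is stored as its C14 enolate so C16 is not epimerised.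

Step 8
Reactants: 11 ethyl (4R,5R,6E,8E,10E)-5-hydroxy-4,6,10-trimethyl-11-(2-methyl-1,3-oxazol-4-yl)-3-oxoundeca-6,8,10-trienoate
Product: 12 ethyl (3S,4S,5R,6E,8E,10E)-3,5-dihydroxy-4,6,10-trimethyl-11-(2-methyl-1,3-oxazol-4-yl)undeca-6,8,10-trienoate
Conditions: Me4NBH(OAc)3, MeCN/AcOH 1:1, −30 °C
Reagents that add atoms: none
Why: Evans–Saksena reduction; the C17 hydroxyl binds the acetoxyborohydride and delivers hydride intramolecularly through a chair, giving the 15,17-anti diol (C15 S).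

Step 9
Reactants: 12 ethyl (3S,4S,5R,6E,8E,10E)-3,5-dihydroxy-4,6,10-trimethyl-11-(2-methyl-1,3-oxazol-4-yl)undeca-6,8,10-trienoate
Product: 13 ethyl (3S,4S,5R,6E,8E,10E)-4,6,10-trimethyl-11-(2-methyl-1,3-oxazol-4-yl)-3,5-bis[(triethylsilyl)oxy]undeca-6,8,10-trienoate
Conditions: Et3SiOTf, 2,6-lutidine, CH2Cl2, −78 to 0 °C
Reagents that add atoms: triethylsilyl trifluoromethanesulfonate (CC[Si](CC)(CC)OS(=O)(=O)C(F)(F)F)
Why: Silyl triflate with a hindered base silylates both secondary alcohols at low temperature without ionising the trienylic C17–O bond.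

Step 10
Reactants: 13 ethyl (3S,4S,5R,6E,8E,10E)-4,6,10-trimethyl-11-(2-methyl-1,3-oxazol-4-yl)-3,5-bis[(triethylsilyl)oxy]undeca-6,8,10-trienoate
Product: 14 (3S,4S,5R,6E,8E,10E)-4,6,10-trimethyl-11-(2-methyl-1,3-oxazol-4-yl)-3,5-bis[(triethylsilyl)oxy]undeca-6,8,10-trienal
Conditions: i-Bu2AlH (1.1 equiv), CH2Cl2, −78 °C; MeOH, Rochelle salt
Reagents that add atoms: none
Why: Partial reduction of the β-silyloxy ester stops at the aldehyde because the aluminium hemiacetal is stable at −78 °C.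

### Fragment B: C1–C12 lactone enyne 34

Step 11
Reactants: 15 prop-2-enoyl chloride; 16 2-(trimethylsilyl)ethanol
Product: 17 2-(trimethylsilyl)ethyl prop-2-enoate
Conditions: Et3N, CH2Cl2, 0 °C
Reagents that add atoms: none
Why: Simple acylation gives the acrylate whose ester is later removed by fluoride together with the silyl ethers.

Step 12
Reactants: 18 dimethyl (2E)-pent-2-enedioate; 19 allylmagnesium bromide
Product: 20 dimethyl 3-(prop-2-en-1-yl)pentanedioate
Conditions: CuBr·SMe2 (1 equiv), Me3SiCl (2 equiv), THF, −78 °C; aq NH4Cl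
Reagents that add atoms: none
Why: Chlorosilane-accelerated conjugate addition of the allylcopper reagent outruns 1,2-addition and γ-deprotonation, and the silyl ketene acetal is hydrolysed on work-up.

Step 13
Reactants: 20 dimethyl 3-(prop-2-en-1-yl)pentanedioate
Product: 21 3-(prop-2-en-1-yl)pentanedioic acid
Conditions: LiOH, THF/H2O, rt; then HCl
Reagents that add atoms: lithium hydroxide ([Li+].[OH-])
Why: Standard saponification of both methyl esters.

Step 14
Reactants: 21 3-(prop-2-en-1-yl)pentanedioic acid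
Product: 22 4-(prop-2-en-1-yl)oxane-2,6-dione
Conditions: Ac2O, reflux; distil
Reagents that add atoms: none
Why: Cyclodehydration of a glutaric acid to its six-membered anhydride is thermodynamically favoured.

Step 15
Reactants: 22 4-(prop-2-en-1-yl)oxane-2,6-dione
Product: 23 (3R)-3-(2-methoxy-2-oxoethyl)hex-5-enoic acid
Conditions: MeOH (10 equiv), (DHQ)2AQN (10 mol %), Et2O, −40 °C
Reagents that add atoms: methanol (CO)
Why: Cinchona-alkaloid general-base-catalysed desymmetrising methanolysis opens one enantiotopic carbonyl and so sets C5; the pseudoenantiomeric (DHQD)2AQN gives the mirror-image half ester, so the sense is fixed by the choice of alkaloid.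

Step 16
Reactants: 23 (3R)-3-(2-methoxy-2-oxoethyl)hex-5-enoic acid; 17 2-(trimethylsilyl)ethyl prop-2-enoate
Product: 24 (3R,5E)-3-(2-methoxy-2-oxoethyl)-7-oxo-7-[2-(trimethylsilyl)ethoxy]hept-5-enoic acid
Conditions: 17 (3 equiv), second-generation Grubbs catalyst (3 mol %), CH2Cl2, 40 °C
Reagents that add atoms: none
Why: Cross-metathesis of a terminal alkene with an acrylate is selective and E-selective, installs the C1–C3 enoate, and removes the alkene that borane would otherwise hydroborate.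

Step 17
Reactants: 24 (3R,5E)-3-(2-methoxy-2-oxoethyl)-7-oxo-7-[2-(trimethylsilyl)ethoxy]hept-5-enoic acid
Product: 25 7-methyl 1-[2-(trimethylsilyl)ethyl] (2E,5R)-5-(2-hydroxyethyl)hept-2-enedioate
Conditions: BH3·SMe2 (1.2 equiv), THF, −10 to 0 °C; MeOH
Reagents that add atoms: none
Why: Borane reduces the free carboxylic acid through its acyloxyborane much faster than it attacks esters or the electron-poor enoate, and the crude alcohol is used at once to avoid lactonisation.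

Step 18
Reactants: 25 7-methyl 1-[2-(trimethylsilyl)ethyl] (2E,5R)-5-(2-hydroxyethyl)hept-2-enedioate
Product: 26 7-methyl 1-[2-(trimethylsilyl)ethyl] (2E,5R)-5-(2-oxoethyl)hept-2-enedioate
Conditions: Dess–Martin periodinane, NaHCO3, CH2Cl2, rt
Reagents that add atoms: none
Why: Dess–Martin oxidation gives the C7 aldehyde under neutral conditions without touching the enoate or the C5 centre.

Step 19
Reactants: 26 7-methyl 1-[2-(trimethylsilyl)ethyl] (2E,5R)-5-(2-oxoethyl)hept-2-enedioate; 27 2-[(2Z)-but-2-en-1-yl]-4,4,5,5-tetramethyl-1,3,2-dioxaborolane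
Product: 29 2-(trimethylsilyl)ethyl (2E)-4-[(2R,4R)-2-[(2R)-but-3-en-2-yl]-6-oxooxan-4-yl]but-2-enoate, via open-chain hydroxy ester 28 (not isolated)
Conditions: (S)-TRIP (5 mol %), 4 Å MS, PhMe, −30 °C; then p-TsOH·H2O (0.2 equiv), CH2Cl2, rt
Reagents that add atoms: none
Why: Chiral-phosphoric-acid-catalysed crotylboration through a closed chair transition state; the Z-crotyl geometry gives the 7,8-syn pair, the (S)-acid (3,3′-bis(2,4,6-triisopropylphenyl)-BINOL hydrogen phosphate) directs Si-face attack (7R,8R), and acid-catalysed lactonisation onto the methyl ester then closes the cis-4,6-disubstituted δ-lactone.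

Step 20
Reactants: 30 propyne
Product: 31 1-bromoprop-1-yne
Conditions: N-bromosuccinimide, AgNO3 (10 mol %), acetone, 0 °C to rt; used as a solution
Reagents that add atoms: N-bromosuccinimide (O=C1CCC(=O)N1Br)
Why: Silver-catalysed electrophilic bromination of a terminal alkyne via the silver acetylide.

Step 21
Reactants: 29 2-(trimethylsilyl)ethyl (2E)-4-[(2R,4R)-2-[(2R)-but-3-en-2-yl]-6-oxooxan-4-yl]but-2-enoate; 32 2-ethenyl-4,4,5,5-tetramethyl-1,3,2-dioxaborolane
Product: 33 2-(trimethylsilyl)ethyl (2E)-4-[(2R,4R)-6-oxo-2-[(2R,3E)-4-(4,4,5,5-tetramethyl-1,3,2-dioxaborolan-2-yl)but-3-en-2-yl]oxan-4-yl]but-2-enoate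
Conditions: 32 (3 equiv), second-generation Hoveyda–Grubbs catalyst (5 mol %), CH2Cl2, 40 °C
Reagents that add atoms: none
Why: Cross-metathesis of the terminal vinyl group with the vinylboronate gives the E-alkenylboronate (C9=C10), while the disubstituted electron-poor enoate is a much slower metathesis partner.

Step 22
Reactants: 33 2-(trimethylsilyl)ethyl (2E)-4-[(2R,4R)-6-oxo-2-[(2R,3E)-4-(4,4,5,5-tetramethyl-1,3,2-dioxaborolan-2-yl)but-3-en-2-yl]oxan-4-yl]but-2-enoate; 31 1-bromoprop-1-yne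
Product: 34 2-(trimethylsilyl)ethyl (2E)-4-[(2R,4R)-2-[(2R,3E)-hept-3-en-5-yn-2-yl]-6-oxooxan-4-yl]but-2-enoate
Conditions: Pd(PPh3)4 (5 mol %), K3PO4 (aq), THF, rt
Reagents that add atoms: none
Why: Suzuki–Miyaura coupling of an alkenylboronate with an alkynyl bromide proceeds with retention of the E geometry under a mild base that the lactone tolerates at room temperature.

### Union and deprotection

Step 23
Reactants: 14 (3S,4S,5R,6E,8E,10E)-4,6,10-trimethyl-11-(2-methyl-1,3-oxazol-4-yl)-3,5-bis[(triethylsilyl)oxy]undeca-6,8,10-trienal; 34 2-(trimethylsilyl)ethyl (2E)-4-[(2R,4R)-2-[(2R,3E)-hept-3-en-5-yn-2-yl]-6-oxooxan-4-yl]but-2-enoate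
Product: 35 2-(trimethylsilyl)ethyl (2E)-4-[(2R,4R)-2-[(2R,3E,5E,7R,9S,10S,11R,12E,14E,16E)-6,10,12,16-tetramethyl-17-(2-methyl-1,3-oxazol-4-yl)-7,9,11-tris[(triethylsilyl)oxy]heptadeca-3,5,12,14,16-pentaen-2-yl]-6-oxooxan-4-yl]but-2-enoate
Conditions: Ni(cod)2 (10 mol %), L*·HBF4 (10 mol %), KOt-Bu (10 mol %), Et3SiH (2 equiv), THF, rt, slow addition of 14 to 34 (1.2 equiv)
Reagents that add atoms: triethylsilane (CC[SiH](CC)CC)
Why: Proposed new method: a ligand-controlled, 1,3-syn-selective nickel-catalysed reductive coupling of a conjugated enyne with a β-silyloxy aldehyde, used as a fragment union. Zerovalent nickel bearing the C2-symmetric carbene L* ((4S,5S)-1,3-bis(2-cyclohexyl-6-methylphenyl)-4,5-diphenylimidazolin-2-ylidene; its antipode is the control, and the one giving 13R is kept) binds the alkyne of 34 with the adjacent alkene as a second π-donor, so oxidative cyclisation with 14 forms the C–C bond at the methyl-bearing alkyne carbon C12 and the chiral carbene selects the aldehyde face (13R, syn to C15–O); Si–H σ-bond metathesis then silylates the Ni–O bond and C–H reductive elimination places H cis to C13, giving the E C11=C12 alkene and the C13 triethylsilyl ether in one step. The β-alkyl enoate and the trisubstituted triene are much weaker π-acceptors than the alkyne. The closest known reaction type is the nickel/N-heterocyclic-carbene/silane aldehyde–alkyne reductive coupling (enantioselective only with simple partners) and the phosphine/borane coupling of enynes, neither shown with a chiral carbene on an enyne, with catalyst-controlled diastereoselection on a β-oxygenated aldehyde, or between two advanced fragments.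

Step 24
Reactants: 35 2-(trimethylsilyl)ethyl (2E)-4-[(2R,4R)-2-[(2R,3E,5E,7R,9S,10S,11R,12E,14E,16E)-6,10,12,16-tetramethyl-17-(2-methyl-1,3-oxazol-4-yl)-7,9,11-tris[(triethylsilyl)oxy]heptadeca-3,5,12,14,16-pentaen-2-yl]-6-oxooxan-4-yl]but-2-enoate
Product: 36 (2E)-4-[(2R,4R)-2-[(2R,3E,5E,7R,9S,10S,11R,12E,14E,16E)-7,9,11-trihydroxy-6,10,12,16-tetramethyl-17-(2-methyl-1,3-oxazol-4-yl)heptadeca-3,5,12,14,16-pentaen-2-yl]-6-oxooxan-4-yl]but-2-enoic acid
Conditions: Bu4NF (6 equiv), THF, 0 °C to rt, dark; aq NH4Cl (pH 5)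
Reagents that add atoms: none
Why: Fluoride cleaves the three Si–O bonds and attacks the ester silicon to trigger β-elimination of ethene and Me3SiF, releasing the triol acid without acid (allylic ionisation) or hydroxide (lactone opening).

## Compound list

1 | 2-methyl-1,3-oxazole-4-carbaldehyde | Cc1nc(C=O)co1 | starting material
2 | 2-(triphenyl-λ5-phosphanylidene)propanal | CC(C=O)=P(c1ccccc1)(c1ccccc1)c1ccccc1 | starting material
3 | (2E)-2-methyl-3-(2-methyl-1,3-oxazol-4-yl)prop-2-enal | CC(/C=O)=C\c1coc(C)n1 | intermediate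
4 | ethyl (2E)-4-(diethoxyphosphoryl)-2-methylbut-2-enoate | CCOC(=O)/C(C)=C/CP(=O)(OCC)OCC | starting material
5 | ethyl (2E,4E,6E)-2,6-dimethyl-7-(2-methyl-1,3-oxazol-4-yl)hepta-2,4,6-trienoate | CC(/C=C/C=C(\C)C(=O)OCC)=C\c1coc(C)n1 | intermediate
6 | (2E,4E,6E)-2,6-dimethyl-7-(2-methyl-1,3-oxazol-4-yl)hepta-2,4,6-trien-1-ol | CC(/C=C/C=C(\C)CO)=C\c1coc(C)n1 | intermediate
7 | (2E,4E,6E)-2,6-dimethyl-7-(2-methyl-1,3-oxazol-4-yl)hepta-2,4,6-trienal | CC(/C=C/C=C(\C)C=O)=C\c1coc(C)n1 | intermediate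
8 | (4R)-4-benzyl-3-propanoyl-1,3-oxazolidin-2-one | CCC(=O)N1[C@H](Cc2ccccc2)COC1=O | starting material
9 | (4R)-4-benzyl-3-[(2R,3R,4E,6E,8E)-3-hydroxy-2,4,8-trimethyl-9-(2-methyl-1,3-oxazol-4-yl)nona-4,6,8-trienoyl]-1,3-oxazolidin-2-one | CC(/C=C/C=C(\C)[C@H](O)[C@@H](C)C(=O)N1[C@H](Cc2ccccc2)COC1=O)=C\c1coc(C)n1 | intermediate
10 | (2R,3R,4E,6E,8E)-3-hydroxy-N-methoxy-N,2,4,8-tetramethyl-9-(2-methyl-1,3-oxazol-4-yl)nona-4,6,8-trienamide | CC(/C=C/C=C(\C)[C@H](O)[C@@H](C)C(=O)N(C)OC)=C\c1coc(C)n1 | intermediate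
11 | ethyl (4R,5R,6E,8E,10E)-5-hydroxy-4,6,10-trimethyl-11-(2-methyl-1,3-oxazol-4-yl)-3-oxoundeca-6,8,10-trienoate | CC(/C=C/C=C(\C)[C@H](O)[C@@H](C)C(=O)CC(=O)OCC)=C\c1coc(C)n1 | intermediate
12 | ethyl (3S,4S,5R,6E,8E,10E)-3,5-dihydroxy-4,6,10-trimethyl-11-(2-methyl-1,3-oxazol-4-yl)undeca-6,8,10-trienoate | CC(/C=C/C=C(\C)[C@H](O)[C@@H](C)[C@@H](O)CC(=O)OCC)=C\c1coc(C)n1 | intermediate
13 | ethyl (3S,4S,5R,6E,8E,10E)-4,6,10-trimethyl-11-(2-methyl-1,3-oxazol-4-yl)-3,5-bis[(triethylsilyl)oxy]undeca-6,8,10-trienoate | CC(/C=C/C=C(\C)[C@H](O[Si](CC)(CC)CC)[C@@H](C)[C@@H](O[Si](CC)(CC)CC)CC(=O)OCC)=C\c1coc(C)n1 | intermediate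
14 | (3S,4S,5R,6E,8E,10E)-4,6,10-trimethyl-11-(2-methyl-1,3-oxazol-4-yl)-3,5-bis[(triethylsilyl)oxy]undeca-6,8,10-trienal | CC(/C=C/C=C(\C)[C@H](O[Si](CC)(CC)CC)[C@@H](C)[C@@H](O[Si](CC)(CC)CC)CC=O)=C\c1coc(C)n1 | intermediate
15 | prop-2-enoyl chloride | C=CC(=O)Cl | starting material
16 | 2-(trimethylsilyl)ethanol | C[Si](C)(C)CCO | starting material
17 | 2-(trimethylsilyl)ethyl prop-2-enoate | C=CC(=O)OCC[Si](C)(C)C | intermediate
18 | dimethyl (2E)-pent-2-enedioate | COC(=O)/C=C/CC(=O)OC | starting material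
19 | allylmagnesium bromide | C=CC[Mg]Br | starting material
20 | dimethyl 3-(prop-2-en-1-yl)pentanedioate | COC(=O)CC(CC=C)CC(=O)OC | intermediate
21 | 3-(prop-2-en-1-yl)pentanedioic acid | OC(=O)CC(CC=C)CC(=O)O | intermediate
22 | 4-(prop-2-en-1-yl)oxane-2,6-dione | C=CCC1CC(=O)OC(=O)C1 | intermediate
23 | (3R)-3-(2-methoxy-2-oxoethyl)hex-5-enoic acid | OC(=O)C[C@@H](CC=C)CC(=O)OC | intermediate
24 | (3R,5E)-3-(2-methoxy-2-oxoethyl)-7-oxo-7-[2-(trimethylsilyl)ethoxy]hept-5-enoic acid | OC(=O)C[C@@H](C/C=C/C(=O)OCC[Si](C)(C)C)CC(=O)OC | intermediate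
25 | 7-methyl 1-[2-(trimethylsilyl)ethyl] (2E,5R)-5-(2-hydroxyethyl)hept-2-enedioate | OCC[C@@H](C/C=C/C(=O)OCC[Si](C)(C)C)CC(=O)OC | intermediate
26 | 7-methyl 1-[2-(trimethylsilyl)ethyl] (2E,5R)-5-(2-oxoethyl)hept-2-enedioate | O=CC[C@@H](C/C=C/C(=O)OCC[Si](C)(C)C)CC(=O)OC | intermediate
27 | 2-[(2Z)-but-2-en-1-yl]-4,4,5,5-tetramethyl-1,3,2-dioxaborolane | C/C=C\CB1OC(C)(C)C(C)(C)O1 | starting material
28 | 7-methyl 1-[2-(trimethylsilyl)ethyl] (2E,5R)-5-[(2R,3R)-2-hydroxy-3-methylpent-4-en-1-yl]hept-2-enedioate | C=C[C@@H](C)[C@H](O)C[C@@H](C/C=C/C(=O)OCC[Si](C)(C)C)CC(=O)OC | intermediate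
29 | 2-(trimethylsilyl)ethyl (2E)-4-[(2R,4R)-2-[(2R)-but-3-en-2-yl]-6-oxooxan-4-yl]but-2-enoate | C=C[C@@H](C)[C@H]1C[C@@H](C/C=C/C(=O)OCC[Si](C)(C)C)CC(=O)O1 | intermediate
30 | propyne | CC#C | starting material
31 | 1-bromoprop-1-yne | CC#CBr | intermediate
32 | 2-ethenyl-4,4,5,5-tetramethyl-1,3,2-dioxaborolane | C=CB1OC(C)(C)C(C)(C)O1 | starting material
33 | 2-(trimethylsilyl)ethyl (2E)-4-[(2R,4R)-6-oxo-2-[(2R,3E)-4-(4,4,5,5-tetramethyl-1,3,2-dioxaborolan-2-yl)but-3-en-2-yl]oxan-4-yl]but-2-enoate | CC1(C)OB(/C=C/[C@@H](C)[C@H]2C[C@@H](C/C=C/C(=O)OCC[Si](C)(C)C)CC(=O)O2)OC1(C)C | intermediate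
34 | 2-(trimethylsilyl)ethyl (2E)-4-[(2R,4R)-2-[(2R,3E)-hept-3-en-5-yn-2-yl]-6-oxooxan-4-yl]but-2-enoate | CC#C/C=C/[C@@H](C)[C@H]1C[C@@H](C/C=C/C(=O)OCC[Si](C)(C)C)CC(=O)O1 | intermediate
35 | 2-(trimethylsilyl)ethyl (2E)-4-[(2R,4R)-2-[(2R,3E,5E,7R,9S,10S,11R,12E,14E,16E)-6,10,12,16-tetramethyl-17-(2-methyl-1,3-oxazol-4-yl)-7,9,11-tris[(triethylsilyl)oxy]heptadeca-3,5,12,14,16-pentaen-2-yl]-6-oxooxan-4-yl]but-2-enoate | CC(/C=C/C=C(\C)[C@H](O[Si](CC)(CC)CC)[C@@H](C)[C@@H](O[Si](CC)(CC)CC)C[C@@H](O[Si](CC)(CC)CC)/C(C)=C/C=C/[C@@H](C)[C@H]1C[C@@H](C/C=C/C(=O)OCC[Si](C)(C)C)CC(=O)O1)=C\c1coc(C)n1 | intermediate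
36 | (2E)-4-[(2R,4R)-2-[(2R,3E,5E,7R,9S,10S,11R,12E,14E,16E)-7,9,11-trihydroxy-6,10,12,16-tetramethyl-17-(2-methyl-1,3-oxazol-4-yl)heptadeca-3,5,12,14,16-pentaen-2-yl]-6-oxooxan-4-yl]but-2-enoic acid (CNP0198746.1) | CC(/C=C/C=C(\C)[C@H](O)[C@@H](C)[C@@H](O)C[C@@H](O)/C(C)=C/C=C/[C@@H](C)[C@H]1C[C@@H](C/C=C/C(=O)O)CC(=O)O1)=C\c1coc(C)n1 | target

## Step count and risks

Total step count: 24. Longest linear sequence: 12 steps (steps 1–10, 23, 24; the lactone branch, steps 12–19, 21–24, is also 12).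

Three steps most likely to fail:

Step 23 (the proposed new coupling). The chiral carbene may give poor 13R/13S selectivity, the silane may simply hydrosilylate the aldehyde, or nickel may be held up by the triene or the enoate. The fallback uses known chemistry, sets out from 34 (with 14 as partner) and comes back at 35. Hydrozirconation of the alkyne of 34 with Cp2Zr(H)Cl (zirconium goes to the methyl-bearing carbon) and iodinolysis with I2 give 2-(trimethylsilyl)ethyl (2E)-4-[(2R,4R)-2-[(2R,3E,5E)-6-iodohepta-3,5-dien-2-yl]-6-oxooxan-4-yl]but-2-enoate F1. A Nozaki–Hiyama–Kishi coupling of F1 with 14 (CrCl2, catalytic NiCl2, chiral sulfonamide ligand for divalent chromium, THF/MeCN) gives the C13 allylic alcohol F2, whose 13-epimer is removed by chromatography. Silylation of F2 with Et3SiOTf and 2,6-lutidine gives 35.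

Step 21 (cross-metathesis to the alkenylboronate). The vinyl group is α-branched and next to the lactone, so the reaction may be slow, give E/Z mixtures or involve the enoate. The fallback sets out from 29 and comes back at 34, bypassing steps 21 and 22. Selective ozonolysis of the terminal alkene (O3, CH2Cl2/MeOH, −78 °C, dye end-point, then Me2S; the enoate is much less reactive) gives 2-(trimethylsilyl)ethyl (2E)-4-[(2R,4R)-6-oxo-2-[(2S)-1-oxopropan-2-yl]oxan-4-yl]but-2-enoate F3. Takai iodo-olefination (CHI3, CrCl2, THF, 0 °C) gives the E-vinyl iodide 2-(trimethylsilyl)ethyl (2E)-4-[(2R,4R)-2-[(2R,3E)-4-iodobut-3-en-2-yl]-6-oxooxan-4-yl]but-2-enoate F4. Sonogashira coupling of F4 with propyne 30 (PdCl2(PPh3)2, CuI, i-Pr2NH, THF) gives 34.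

Step 24 (global deprotection). Basic Bu4NF may open or transacylate the lactone, or degrade the polyene, before the 2-(trimethylsilyl)ethyl ester is fully cleaved. The fallback sets out from 35 and comes back at 36 by a two-stage unmasking. HF·pyridine buffered with pyridine (THF, 0 °C) removes only the three triethylsilyl ethers to give the triol ester 2-(trimethylsilyl)ethyl (2E)-4-[(2R,4R)-2-[(2R,3E,5E,7R,9S,10S,11R,12E,14E,16E)-7,9,11-trihydroxy-6,10,12,16-tetramethyl-17-(2-methyl-1,3-oxazol-4-yl)heptadeca-3,5,12,14,16-pentaen-2-yl]-6-oxooxan-4-yl]but-2-enoate F5. Anhydrous, weakly basic tris(dimethylamino)sulfonium difluorotrimethylsilicate (DMF, 0 °C) then cleaves the ester of F5 to give 36.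

## Further compounds

F1 | step 23 | 2-(trimethylsilyl)ethyl (2E)-4-[(2R,4R)-2-[(2R,3E,5E)-6-iodohepta-3,5-dien-2-yl]-6-oxooxan-4-yl]but-2-enoate | I/C(C)=C/C=C/[C@@H](C)[C@H]1C[C@@H](C/C=C/C(=O)OCC[Si](C)(C)C)CC(=O)O1
F2 | step 23 | C13 allylic alcohol: compound 35 with a free 13R hydroxyl in place of the C13 triethylsilyl ether | CC(/C=C/C=C(\C)[C@H](O[Si](CC)(CC)CC)[C@@H](C)[C@@H](O[Si](CC)(CC)CC)C[C@@H](O)/C(C)=C/C=C/[C@@H](C)[C@H]1C[C@@H](C/C=C/C(=O)OCC[Si](C)(C)C)CC(=O)O1)=C\c1coc(C)n1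
F3 | step 21 | 2-(trimethylsilyl)ethyl (2E)-4-[(2R,4R)-6-oxo-2-[(2S)-1-oxopropan-2-yl]oxan-4-yl]but-2-enoate | O=C[C@@H](C)[C@H]1C[C@@H](C/C=C/C(=O)OCC[Si](C)(C)C)CC(=O)O1
F4 | step 21 | 2-(trimethylsilyl)ethyl (2E)-4-[(2R,4R)-2-[(2R,3E)-4-iodobut-3-en-2-yl]-6-oxooxan-4-yl]but-2-enoate | I/C=C/[C@@H](C)[C@H]1C[C@@H](C/C=C/C(=O)OCC[Si](C)(C)C)CC(=O)O1
F5 | step 24 | 2-(trimethylsilyl)ethyl ester of the target triol (compound 36 esterified at C1) | CC(/C=C/C=C(\C)[C@H](O)[C@@H](C)[C@@H](O)C[C@@H](O)/C(C)=C/C=C/[C@@H](C)[C@H]1C[C@@H](C/C=C/C(=O)OCC[Si](C)(C)C)CC(=O)O1)=C\c1coc(C)n1
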